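## The problem

The target is a trimer of 3',4',5,7-tetrahydroxyflavan units. The upper and middle units are (2R,3R), 2,3-cis flavan-3-ols joined by a carbon–carbon bond from C4 of the upper unit (aryl β, trans to the 3-hydroxyl) to C8 of ring A of the middle unit. C4 of the middle unit carries a β-oxygen, again trans to its 3-hydroxyl, and this oxygen bridges to C4 of the lower unit, a (2S,3S,4S)-flavan-3,4-diol in which aryl group, hydroxyl and ether oxygen are all cis. Of the nine stereocentres, C2 and C3 of the middle and lower units can be bought, the lower pair in the enantiomeric series; the other five must be made. Three neighbour effects are available for them. A 3-alkoxy group sends a nucleophile to the trans face of a C4 cation (middle C4). It sends hydride to a C4 ketone so that the hydroxyl ends cis (lower C4). The C4 aryl group of the upper unit should send a nucleophile at C2 to the opposite face. The molecule will not tolerate rough treatment: the phloroglucinol rings are nucleophilic at C6 and C8 and easily oxidised, the C4–C8 bond and above all the doubly benzylic C4–O–C4 ether ionise with acid, and the free phenols are base- and air-sensitive. The phenols therefore stay masked to the end and the ether is made late, without acid. The feature that opens the structure is upper C4: it is bonded to C4a of its own ring A, ortho to the O1-bearing C8a, and to C8 of the middle unit. It is therefore the methide carbon of an o-quinone methide that already carries the middle unit, and the remaining ring atoms C3 (oxygenated) and C2 are the two carbons of an α-alkoxy acetaldehyde.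

## Retrosynthesis

**Protecting groups.** The last operation removes fifteen benzyl groups from 29 to give 30. Benzyl is preferred to silyl or acyl because it survives organolithium reagents, Lewis acids and quinone oxidation and leaves under neutral conditions. The forward step must spare the ring C–O bonds and the inter-unit ether, which are benzylic too but secondary and crowded.

**Inter-unit ether.** In 29 the ether oxygen is cut from C4 of the middle unit, giving thioether 22 and alcohol 28. The neighbouring cut at C4 of the lower unit is rejected: a cation there would be attacked trans to its 3-substituent and give the wrong 3,4-trans ether. At middle C4 the same preference gives the required 4β bond, and the cis C4–O bond of 28 is never broken. The precursors are a dimer and a monomer. The forward reaction must be a kinetic O-alkylation of a hindered secondary alcohol in the absence of acid, which calls for a sulfur leaving group that a soft silver salt activates.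

**Activation of middle C4.** Thioether 22 is traced through glycol ether 21 to the decabenzyl dimer 20 by cutting C4–S, then C4–O, back to C4–H. Carrying the sulfur from the monomer stage would expose it to bromination, organolithium and Lewis acid steps, so late oxidation is shorter. The oxidant must choose the C4 methylene of the middle unit over the C4 methine and the C2 positions of the dimer.

**Lower unit.** The all-cis alcohol 28 comes from ketone 27 by hydride delivery anti to the 3-benzyloxy group. Ketone 27 comes from the trans alcohol 26, and 26 from C4–H oxidation of 25. Direct oxygenation gives only the trans alcohol, hence the detour through the ketone. Benzyl ethers 25 and 24 lead back to 23, which supplies C2 and C3.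

**Upper C2–aryl bond.** In 20 the bond from upper C2 to its catechol ring is cut, giving sulfone 16 and arylzinc 19 (from bromide 17 through 18); 16 comes from lactol 15. The aryl group must be the incoming nucleophile: it should enter anti to the bulky C4 substituent and cis to the 3-benzyloxy group, which is the 2,3-cis-3,4-trans pattern. Adding hydride last to a 2-aryl cation would put hydrogen on that face and the aryl group on the wrong one. A simple catechol diether as Friedel–Crafts partner is rejected because the three benzyloxylated rings A of the substrate are better nucleophiles and would oligomerise the cation; an organozinc reagent outruns them. The forward step needs an anomeric leaving group that a mild Lewis acid ionises in the presence of the organometal.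

**Upper ring C (key cut).** In 15 the C3–C4 and O1–C2 bonds are cut, giving o-quinone methide 12 and the enamine 13 of aldehyde 11 by way of hydroxy aldehyde 14; 12 arises from benzhydrol 10. The neighbouring cut, C4–C8 by cationic coupling of two flavan units, is shorter but leaves the C8/C6 choice and the degree of oligomerisation to the electronic bias of the nucleophile. The chosen cut fixes the C4–C8 bond beforehand and builds the ring from an achiral two-carbon piece. One ring, two skeletal bonds and two stereocentres form in one operation. The forward reaction must set C3 and C4 as trans with the 4β sense under catalyst control.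

**The benzhydrol.** 10 is the desilylated form of 9, and 9 is cut between the carbinol carbon and C8 of the middle unit into aryllithium 8 and aldehyde 7. Friedel–Crafts hydroxyalkylation of 3 would again have to choose between C8 and C6; bromine in 4 fixes the site. Both pieces are simple derivatives of commercial compounds.

**Building blocks.** 4 comes from 3, 2 and 1 by benzylation and C8 bromination; 7 comes from 6 and 5 by selective benzylation and silylation.

## Roads not taken

**Alternative 1:** The cut runs through ring A of the middle unit, removing the C8a–C4a and C5–C6 bonds. That leaves cyclobutenone A2, with the finished upper unit on its saturated carbon, and siloxyalkyne A3, with the open C2–C3–C4 chain of the middle unit. Forward, heating opens A2 to a vinylketene, which adds to A3 in a [2+2] sense; four-electron opening, six-electron closure and tautomerisation (Danheiser benzannulation) give phenol A1.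
- Merits: the hexasubstituted ring is regiodefined, its C5 oxygen and C8a hydroxyl are differentiated, and all upper stereocentres come from the chiral pool and the reliable trans substitution at C4.
- Weak points: A2 has no obvious short preparation. A3 needs its two stereocentres from an asymmetric dihydroxylation sequence. The six-electron closure must form a bond to the carbon bearing the whole upper unit. After A1, ring C still has to be closed with inversion at the benzylic carbon and the silyl group exchanged for benzyl before the same late operations as steps 11, 12, 18 and 19.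
- Comparison: this road is better in one respect, since no catalyst has to set a crowded benzhydrylic stereocentre. The chosen plan sets against that an intact chiral-pool middle unit, mild conditions and roughly half the step count.

**Alternative 2:** The cut is the C3=C4 bond of the lower ring. A titanium alkylidene would join the ester carbonyl and the terminal alkene of ester A5 and close the lower pyran as 4-alkoxy-2H-chromene A4, which already contains the inter-unit ether.
- Merits: the critical C–O bond is made by acylation, where O versus C attack and re-ionisation are not an issue, and the dimer is used as the cheap nucleophile.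
- Weak points: the ester carbonyl is flanked by two ortho alkoxy groups. The aryl 1-arylallyl ether in A5 is prone to ionisation and [3,3] rearrangement. A4 is an acid-labile enol ether whose hydrolysis cleaves the very bond that was secured. The lower C3 and C4 centres must then be set on A4, and syn hydroboration would give 3,4-trans, not the all-cis pattern.
- Comparison: this road is better at forming the ether bond itself. The chosen plan sets against that a lower unit whose three stereocentres are fixed before coupling, so that the etherification defines both C4 configurations at once.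

**Alternative 3:** The cut removes C4a–C4 and O1–C2 of the middle ring C. Hub phenol A7, as its bromomagnesium salt, would add through its free ortho carbon to cis-epoxy aldehyde A8; the phenoxide then opens the epoxide at the benzylic carbon with inversion to give the 2,3-cis flavan-3,4-diol A6.
- Merits: A7 comes from the most reliable C–C coupling in this field, since the nucleophile is symmetrical. The middle C4 oxygen arrives with the ring, so no dimer has to be oxidised. The 2,3-cis relation follows from the epoxide geometry.
- Weak points: A8 is an electron-rich benzylic epoxide and an α-epoxy aldehyde at once, hard to obtain enantiopure and easily rearranged. Ortho versus para attack and six- versus five-membered epoxide opening must both go the right way. The 3- and 4-hydroxyls of A6 then need to be told apart.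
- Comparison: this road is better in avoiding the late C–H oxidation of step 11. The chosen plan sets against that a middle unit taken whole from the chiral pool and no diol differentiation.

Key step: step 8

Assumptions on the chemistry:
- (+)-Epicatechin 23, the (2S,3S) enantiomer of 1, is taken as a purchasable chiral-pool compound, because the lower unit has the 2S,3S configuration and reduction of an achiral flavonol cannot deliver it without a further asymmetric step.
- The carbinol carbon of 9 and 10 and the anomeric carbon of 15 and 16 are carried as epimer mixtures, since each becomes trigonal in a later ionisation.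
- 21 and 22 are drawn as the expected 4β epimers; either C4 epimer would serve in step 18.

## Steps

Step 1
Reactants: 1 (−)-epicatechin
Product: 2 5,7,3',4'-tetra-O-benzyl-(−)-epicatechin
Conditions: BnBr, K2CO3, DMF, 0 °C to rt
Reagents that add atoms: benzyl bromide, BrCc1ccccc1
Why: Williamson etherification of the four phenols; the much less acidic secondary 3-hydroxyl should stay free under carbonate, and C2 and C3 are untouched.

Step 2
Reactants: 2 5,7,3',4'-tetra-O-benzyl-(−)-epicatechin
Product: 3 3,5,7,3',4'-penta-O-benzyl-(−)-epicatechin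
Conditions: NaH, BnBr, n-Bu4NI (cat.), DMF, 0 °C to rt
Reagents that add atoms: benzyl bromide, BrCc1ccccc1
Why: Williamson alkylation of the sodium alkoxide; a non-participating ether at O3 is needed for the organolithium step and for trans attack at C4 later.

Step 3
Reactants: 3 3,5,7,3',4'-penta-O-benzyl-(−)-epicatechin
Product: 4 8-bromo-3,5,7,3',4'-penta-O-benzyl-(−)-epicatechin
Conditions: NBS, CH2Cl2, −78 °C to rt
Reagents that add atoms: N-bromosuccinimide, O=C1CCC(=O)N1Br
Why: Electrophilic aromatic bromination; in 3-O-protected tetra-O-benzyl flavan-3-ols C8 is the more reactive of the two free ring A positions, so one equivalent should give the 8-bromide.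

Step 4
Reactants: 5 2,4,6-trihydroxybenzaldehyde
Product: 6 2-hydroxy-4,6-bis(benzyloxy)benzaldehyde
Conditions: BnBr (2 equiv), K2CO3, DMF, 0 °C to rt
Reagents that add atoms: benzyl bromide, BrCc1ccccc1
Why: Williamson etherification; after the para and one ortho hydroxyl have reacted, the remaining hydroxyl is hydrogen-bonded to the formyl group and is the slowest to alkylate.

Step 5
Reactants: 6 2-hydroxy-4,6-bis(benzyloxy)benzaldehyde
Product: 7 2-(tert-butyldimethylsilyloxy)-4,6-bis(benzyloxy)benzaldehyde
Conditions: TBSCl, imidazole, DMF, rt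
Reagents that add atoms: tert-butyldimethylsilyl chloride, CC(C)(C)[Si](C)(C)Cl
Why: Silylation of the phenol gives a neutral, more electrophilic aldehyde for the organolithium addition and a group that fluoride removes without touching benzyl ethers.

Step 6
Reactants: 4 8-bromo-3,5,7,3',4'-penta-O-benzyl-(−)-epicatechin; 7 2-(tert-butyldimethylsilyloxy)-4,6-bis(benzyloxy)benzaldehyde
Product: 9 [2-(tert-butyldimethylsilyloxy)-4,6-bis(benzyloxy)phenyl](penta-O-benzylepicatechin-8-yl)methanol as carbinol epimers, via 8-lithio-penta-O-benzylepicatechin 8 (not isolated)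
Conditions: n-BuLi, THF, −78 °C; then 7, −78 °C; AcOH in THF, −78 °C
Reagents that add atoms: none
Why: Bromine–lithium exchange followed by 1,2-addition of the aryllithium to the aldehyde forms the future C4–C8 bond with the regiochemistry fixed by the bromine; the cold acidic quench is meant to forestall O-to-O silyl migration in the lithium alkoxide.

Step 7
Reactants: 9 [2-(tert-butyldimethylsilyloxy)-4,6-bis(benzyloxy)phenyl](penta-O-benzylepicatechin-8-yl)methanol
Product: 10 [2-hydroxy-4,6-bis(benzyloxy)phenyl](penta-O-benzylepicatechin-8-yl)methanol as carbinol epimers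
Conditions: n-Bu4NF, AcOH, THF, 0 °C
Reagents that add atoms: none
Why: Fluoride cleavage of the aryl silyl ether under buffered, non-acidic conditions, in which the benzhydrol cannot ionise (hydroxide is not lost from a phenoxide); the product should be handled on base-washed silica.

Step 8
Reactants: 10 [2-hydroxy-4,6-bis(benzyloxy)phenyl](penta-O-benzylepicatechin-8-yl)methanol; 11 benzyloxyacetaldehyde
Product: 15 (3R,4R)-3,5,7-tris(benzyloxy)-4-(penta-O-benzylepicatechin-8-yl)chroman-2-ol as anomers, via o-quinone methide 12 (not isolated), via catalyst enamine of benzyloxyacetaldehyde 13 (not isolated), via open hydroxy aldehyde 14 (not isolated)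
Conditions: (S)-α,α-diphenylprolinol trimethylsilyl ether (20 mol %), PhCO2H (20 mol %), 11 (3 equiv), CH2Cl2, 0 °C to rt, slow addition of 10; aqueous work-up
Reagents that add atoms: none
Why: Benzoic acid dehydrates the doubly activated benzhydrol 10 to o-quinone methide 12 while the amine condenses with 11 to the E-enamine 13; the enamine α-carbon adds to the methide carbon (C3–C4) with rearomatisation of ring A, the iminium ion is hydrolysed by the water just released to hydroxy aldehyde 14, and the phenol oxygen closes ring C by 6-exo-trig hemiacetal formation (O1–C2), which frees the catalyst. The closest known reaction type is the diarylprolinol silyl ether catalysed formal [4+2] addition of aldehydes to o-quinone methides generated in situ from o-hydroxybenzhydrols, which gives 3,4-disubstituted chroman-2-ols. C3 is controlled by the catalyst: the diphenyl(silyloxy)methyl group blocks one face of 13, and the S catalyst should place the electrophile so that C3 is R. C4 is controlled by the relative topicity of the two trigonal carbons: in the synclinal open transition state usual for enamine Michael additions the methide oxygen lies near the enamine nitrogen and the methide aryl group points away from the pyrrolidine, which with the aryl group anti to the methide carbonyl gives 4R and hence 3,4-trans. The step needs the 3,4-trans relation and the 4β absolute sense; the catalyst is expected to override the remote stereocentres of the middle unit, and a 3-epimer can drain to the trans lactol through the open aldehyde because trans places the benzyloxy group anti to the quasi-axial C4 aryl group. Chemoselectivity rests on the substrate: only the carbinol carbon can ionise, only the ortho phenol can close the ring, and the enamine is a far better nucleophile than the benzyloxylated rings that could otherwise capture 12. The hemiacetal carbon forms as both anomers, which is immaterial because it becomes trigonal again in steps 9 and 10.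

Step 9
Reactants: 15 (3R,4R)-3,5,7-tris(benzyloxy)-4-(penta-O-benzylepicatechin-8-yl)chroman-2-ol
Product: 16 (3R,4R)-3,5,7-tris(benzyloxy)-2-(phenylsulfonyl)-4-(penta-O-benzylepicatechin-8-yl)chroman as anomers
Conditions: PhSO2H, CaCl2, CH2Cl2, rt
Reagents that add atoms: benzenesulfinic acid, O=S(O)c1ccccc1
Why: Acid-promoted exchange of the anomeric hydroxyl for sulfinate through the cyclic oxocarbenium ion, the standard preparation of 2-(arylsulfonyl) cyclic ethers from lactols; sulfinate is a far better nucleophile than the arene rings, and C3 and C4 are not involved.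

Step 10
Reactants: 16 (3R,4R)-3,5,7-tris(benzyloxy)-2-(phenylsulfonyl)-4-(penta-O-benzylepicatechin-8-yl)chroman; 17 4-bromo-1,2-bis(benzyloxy)benzene
Product: 20 deca-O-benzyl epicatechin-(4β→8)-epicatechin, via 3,4-bis(benzyloxy)phenylmagnesium bromide 18 (not isolated), via 3,4-bis(benzyloxy)phenylzinc bromide 19 (not isolated)
Conditions: 17, Mg, THF; ZnBr2, THF, 0 °C to rt; then 16, rt
Reagents that add atoms: none
Why: Substitution of a 2-(arylsulfonyl) cyclic ether by an organozinc reagent: the zinc and magnesium halides ionise the sulfone and the arylzinc transfers its aryl group to the oxocarbenium carbon faster than any ring A of the substrate can. The aryl group should enter anti to the C4 substituent and cis to the 3-benzyloxy group (axial attack on the half-chair with the 3-alkoxy group quasi-equatorial, and 1,3-diaxial blocking of the other face by the C4 aryl group), which sets C2 as in epicatechin.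

Step 11
Reactants: 20 deca-O-benzyl epicatechin-(4β→8)-epicatechin
Product: 21 deca-O-benzyl epicatechin-(4β→8)-4β-(2-hydroxyethoxy)epicatechin
Conditions: DDQ, HOCH2CH2OH, CH2Cl2, rt
Reagents that add atoms: ethylene glycol, OCCO
Why: Quinone-mediated benzylic oxidation: DDQ abstracts hydride from the C4 methylene of the lower flavan unit of the dimer, whose axial C–H is aligned with ring A, and the glycol traps the cation trans to the 3-benzyloxy group. The C4–H of the upper unit is quasi-equatorial and buried between two tetra-substituted rings and should be left alone.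

Step 12
Reactants: 21 deca-O-benzyl epicatechin-(4β→8)-4β-(2-hydroxyethoxy)epicatechin
Product: 22 deca-O-benzyl epicatechin-(4β→8)-4β-(1,3-benzothiazol-2-ylthio)epicatechin
Conditions: 2-mercaptobenzothiazole, BF3·OEt2, CH2Cl2, −40 to 0 °C
Reagents that add atoms: 2-mercaptobenzothiazole, Sc1nc2ccccc2s1
Why: Lewis acid mediated SN1 exchange of the C4 alkoxy group for the thiol, known for 4-(2-hydroxyethoxy)flavans; the soft sulfur nucleophile captures the cation irreversibly enough at low temperature that the C4–C8 bond should not be cleaved.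

Step 13
Reactants: 23 (+)-epicatechin
Product: 24 5,7,3',4'-tetra-O-benzyl-(+)-epicatechin
Conditions: BnBr, K2CO3, DMF, 0 °C to rt
Reagents that add atoms: benzyl bromide, BrCc1ccccc1
Why: Williamson etherification of the four phenols, as in step 1.

Step 14
Reactants: 24 5,7,3',4'-tetra-O-benzyl-(+)-epicatechin
Product: 25 3,5,7,3',4'-penta-O-benzyl-(+)-epicatechin
Conditions: NaH, BnBr, n-Bu4NI (cat.), DMF, 0 °C to rt
Reagents that add atoms: benzyl bromide, BrCc1ccccc1
Why: Williamson alkylation of the 3-alkoxide, as in step 2; the 3-hydroxyl must be blocked so that only the C4 hydroxyl acts as nucleophile in step 18.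

Step 15
Reactants: 25 3,5,7,3',4'-penta-O-benzyl-(+)-epicatechin
Product: 26 (2S,3S,4R)-3,5,7-tris(benzyloxy)-2-[3,4-bis(benzyloxy)phenyl]chroman-4-ol (2,3-cis-3,4-trans)
Conditions: DDQ, H2O, CH2Cl2/THF, rt
Reagents that add atoms: water, O
Why: Quinone-mediated benzylic hydroxylation at C4, with water adding trans to the 3-benzyloxy group; the new configuration does not matter because C4 becomes a ketone in the next step.

Step 16
Reactants: 26 (2S,3S,4R)-3,5,7-tris(benzyloxy)-2-[3,4-bis(benzyloxy)phenyl]chroman-4-ol
Product: 27 (2S)-2,3-cis-3,5,7-tris(benzyloxy)-2-[3,4-bis(benzyloxy)phenyl]chroman-4-one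
Conditions: Dess–Martin periodinane, CH2Cl2, rt
Reagents that add atoms: none
Why: Dess–Martin oxidation of the secondary benzylic alcohol under non-basic conditions, so that the base-sensitive 2,3-cis α-alkoxy ketone is neither epimerised at C3 nor opened to the chalcone.

Step 17
Reactants: 27 (2S)-2,3-cis-3,5,7-tris(benzyloxy)-2-[3,4-bis(benzyloxy)phenyl]chroman-4-one
Product: 28 (2S,3S,4S)-3,5,7-tris(benzyloxy)-2-[3,4-bis(benzyloxy)phenyl]chroman-4-ol (all-cis)
Conditions: LiBH(s-Bu)3, THF, −78 °C
Reagents that add atoms: none
Why: Substrate-controlled ketone reduction: the bulky borohydride attacks C4 from the face anti to the axial 3-benzyloxy group, so the new hydroxyl ends cis to both the C3 oxygen and the C2 aryl group (4S); low temperature and an aprotic medium protect the cis ketone.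

Step 18
Reactants: 22 deca-O-benzyl epicatechin-(4β→8)-4β-(1,3-benzothiazol-2-ylthio)epicatechin; 28 (2S,3S,4S)-3,5,7-tris(benzyloxy)-2-[3,4-bis(benzyloxy)phenyl]chroman-4-ol
Product: 29 pentadeca-O-benzyl ether of 30
Conditions: AgBF4, 2,6-di-tert-butyl-4-methylpyridine, 4 Å MS, THF, −40 to 0 °C, dark
Reagents that add atoms: none
Why: Thiophilic activation of the heteroaryl thioether by the silver salt, the counterpart of a thioimidate glycosylation, gives the C4 cation of the middle unit, and the hydroxyl of 28 adds trans to the 3-benzyloxy group (4β). The cis C4–O bond of 28 is not broken and keeps its configuration, and the hindered base removes the acid that could re-ionise either benzylic C–O bond of the product.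

Step 19
Reactants: 29 pentadeca-O-benzyl ether of 30
Product: 30 CNP0310719.1
Conditions: H2 (1 atm), Pd(OH)2/C, THF/MeOH/H2O, rt
Reagents that add atoms: none
Why: Catalytic hydrogenolysis of twelve aryl and three alkyl benzyl ethers under neutral conditions, as is usual for benzylated oligomeric flavan-3-ols; the inter-unit ether and the C2–O1 bonds are secondary, flanked by substituents on both sides and should survive as the ring ethers of this class do.

## Compound list

1 | (−)-epicatechin, (2R,3R) | Oc1cc(O)c2c(c1)O[C@H](c1ccc(O)c(O)c1)[C@H](O)C2 | starting material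
2 | 5,7,3',4'-tetra-O-benzyl-(−)-epicatechin, (2R,3R), 3-OH free | c9ccccc9COc1cc(OCc9ccccc9)c2c(c1)O[C@H](c1ccc(OCc9ccccc9)c(OCc9ccccc9)c1)[C@H](O)C2 | intermediate
3 | 3,5,7,3',4'-penta-O-benzyl-(−)-epicatechin, (2R,3R) | c9ccccc9COc1cc(OCc9ccccc9)c2c(c1)O[C@H](c1ccc(OCc9ccccc9)c(OCc9ccccc9)c1)[C@H](OCc9ccccc9)C2 | intermediate
4 | 8-bromo-3,5,7,3',4'-penta-O-benzyl-(−)-epicatechin | Brc1c(OCc9ccccc9)cc(OCc9ccccc9)c2c1O[C@H](c1ccc(OCc9ccccc9)c(OCc9ccccc9)c1)[C@H](OCc9ccccc9)C2 | intermediate
5 | 2,4,6-trihydroxybenzaldehyde | O=Cc1c(O)cc(O)cc1O | starting material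
6 | 2-hydroxy-4,6-bis(benzyloxy)benzaldehyde | O=Cc1c(O)cc(OCc9ccccc9)cc1OCc9ccccc9 | intermediate
7 | 2-(tert-butyldimethylsilyloxy)-4,6-bis(benzyloxy)benzaldehyde | O=Cc1c(O[Si](C)(C)C(C)(C)C)cc(OCc9ccccc9)cc1OCc9ccccc9 | intermediate
8 | 8-lithio-3,5,7,3',4'-penta-O-benzyl-(−)-epicatechin | [Li]c1c(OCc9ccccc9)cc(OCc9ccccc9)c2c1O[C@H](c1ccc(OCc9ccccc9)c(OCc9ccccc9)c1)[C@H](OCc9ccccc9)C2 | intermediate
9 | [2-(tert-butyldimethylsilyloxy)-4,6-bis(benzyloxy)phenyl](penta-O-benzylepicatechin-8-yl)methanol, carbinol epimers | CC(C)(C)[Si](C)(C)Oc1cc(OCc9ccccc9)cc(OCc9ccccc9)c1C(O)c1c(OCc9ccccc9)cc(OCc9ccccc9)c2c1O[C@H](c1ccc(OCc9ccccc9)c(OCc9ccccc9)c1)[C@H](OCc9ccccc9)C2 | intermediate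
10 | [2-hydroxy-4,6-bis(benzyloxy)phenyl](penta-O-benzylepicatechin-8-yl)methanol, carbinol epimers | Oc1cc(OCc9ccccc9)cc(OCc9ccccc9)c1C(O)c1c(OCc9ccccc9)cc(OCc9ccccc9)c2c1O[C@H](c1ccc(OCc9ccccc9)c(OCc9ccccc9)c1)[C@H](OCc9ccccc9)C2 | intermediate
11 | benzyloxyacetaldehyde | O=CCOCc1ccccc1 | starting material
12 | 3,5-bis(benzyloxy)-6-[(penta-O-benzylepicatechin-8-yl)methylidene]cyclohexa-2,4-dien-1-one (o-quinone methide, double-bond geometry not fixed) | O=C1C=C(OCc9ccccc9)C=C(OCc9ccccc9)C1=Cc1c(OCc9ccccc9)cc(OCc9ccccc9)c2c1O[C@H](c1ccc(OCc9ccccc9)c(OCc9ccccc9)c1)[C@H](OCc9ccccc9)C2 | intermediate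
13 | (E)-enamine of benzyloxyacetaldehyde and (S)-α,α-diphenylprolinol trimethylsilyl ether | C[Si](C)(C)OC(c1ccccc1)(c1ccccc1)[C@@H]1CCCN1/C=C/OCc1ccccc1 | intermediate
14 | (2R,3R)-2-benzyloxy-3-[2-hydroxy-4,6-bis(benzyloxy)phenyl]-3-(penta-O-benzylepicatechin-8-yl)propanal | O=C[C@H](OCc9ccccc9)[C@H](c1c(O)cc(OCc9ccccc9)cc1OCc9ccccc9)c1c(OCc9ccccc9)cc(OCc9ccccc9)c2c1O[C@H](c1ccc(OCc9ccccc9)c(OCc9ccccc9)c1)[C@H](OCc9ccccc9)C2 | intermediate
15 | (3R,4R)-3,5,7-tris(benzyloxy)-4-(penta-O-benzylepicatechin-8-yl)chroman-2-ol, 3,4-trans, anomers | c9ccccc9COc1cc(OCc9ccccc9)c2c(c1)OC(O)[C@H](OCc9ccccc9)[C@H]2c1c(OCc9ccccc9)cc(OCc9ccccc9)c2c1O[C@H](c1ccc(OCc9ccccc9)c(OCc9ccccc9)c1)[C@H](OCc9ccccc9)C2 | intermediate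
16 | (3R,4R)-3,5,7-tris(benzyloxy)-2-(phenylsulfonyl)-4-(penta-O-benzylepicatechin-8-yl)chroman, 3,4-trans, anomers | c9ccccc9COc1cc(OCc9ccccc9)c2c(c1)OC(S(=O)(=O)c9ccccc9)[C@H](OCc9ccccc9)[C@H]2c1c(OCc9ccccc9)cc(OCc9ccccc9)c2c1O[C@H](c1ccc(OCc9ccccc9)c(OCc9ccccc9)c1)[C@H](OCc9ccccc9)C2 | intermediate
17 | 4-bromo-1,2-bis(benzyloxy)benzene | Brc1ccc(OCc9ccccc9)c(OCc9ccccc9)c1 | starting material
18 | 3,4-bis(benzyloxy)phenylmagnesium bromide | Br[Mg]c1ccc(OCc9ccccc9)c(OCc9ccccc9)c1 | intermediate
19 | 3,4-bis(benzyloxy)phenylzinc bromide | Br[Zn]c1ccc(OCc9ccccc9)c(OCc9ccccc9)c1 | intermediate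
20 | deca-O-benzyl epicatechin-(4β→8)-epicatechin; both units (2R,3R), upper unit 2,3-cis-3,4-trans | c9ccccc9COc1cc(OCc9ccccc9)c2c(c1)O[C@H](c1ccc(OCc9ccccc9)c(OCc9ccccc9)c1)[C@H](OCc9ccccc9)[C@H]2c1c(OCc9ccccc9)cc(OCc9ccccc9)c2c1O[C@H](c1ccc(OCc9ccccc9)c(OCc9ccccc9)c1)[C@H](OCc9ccccc9)C2 | intermediate
21 | deca-O-benzyl epicatechin-(4β→8)-4β-(2-hydroxyethoxy)epicatechin (glycol ether trans to 3-OBn of the lower unit of the dimer) | c9ccccc9COc1cc(OCc9ccccc9)c2c(c1)O[C@H](c1ccc(OCc9ccccc9)c(OCc9ccccc9)c1)[C@H](OCc9ccccc9)[C@H]2c1c(OCc9ccccc9)cc(OCc9ccccc9)c2c1O[C@H](c1ccc(OCc9ccccc9)c(OCc9ccccc9)c1)[C@H](OCc9ccccc9)[C@H]2OCCO | intermediate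
22 | deca-O-benzyl epicatechin-(4β→8)-4β-(1,3-benzothiazol-2-ylthio)epicatechin | c9ccccc9COc1cc(OCc9ccccc9)c2c(c1)O[C@H](c1ccc(OCc9ccccc9)c(OCc9ccccc9)c1)[C@H](OCc9ccccc9)[C@H]2c1c(OCc9ccccc9)cc(OCc9ccccc9)c2c1O[C@H](c1ccc(OCc9ccccc9)c(OCc9ccccc9)c1)[C@H](OCc9ccccc9)[C@H]2Sc1nc3ccccc3s1 | intermediate
23 | (+)-epicatechin, (2S,3S) | Oc1cc(O)c2c(c1)O[C@@H](c1ccc(O)c(O)c1)[C@@H](O)C2 | starting material
24 | 5,7,3',4'-tetra-O-benzyl-(+)-epicatechin, (2S,3S) | c9ccccc9COc1cc(OCc9ccccc9)c2c(c1)O[C@@H](c1ccc(OCc9ccccc9)c(OCc9ccccc9)c1)[C@@H](O)C2 | intermediate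
25 | 3,5,7,3',4'-penta-O-benzyl-(+)-epicatechin, (2S,3S) | c9ccccc9COc1cc(OCc9ccccc9)c2c(c1)O[C@@H](c1ccc(OCc9ccccc9)c(OCc9ccccc9)c1)[C@@H](OCc9ccccc9)C2 | intermediate
26 | (2S,3S,4R)-3,5,7-tris(benzyloxy)-2-[3,4-bis(benzyloxy)phenyl]chroman-4-ol, 2,3-cis-3,4-trans | c9ccccc9COc1cc(OCc9ccccc9)c2c(c1)O[C@@H](c1ccc(OCc9ccccc9)c(OCc9ccccc9)c1)[C@@H](OCc9ccccc9)[C@@H]2O | intermediate
27 | (2S)-2,3-cis-3,5,7-tris(benzyloxy)-2-[3,4-bis(benzyloxy)phenyl]chroman-4-one | c9ccccc9COc1cc(OCc9ccccc9)c2c(c1)O[C@@H](c1ccc(OCc9ccccc9)c(OCc9ccccc9)c1)[C@@H](OCc9ccccc9)C2=O | intermediate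
28 | (2S,3S,4S)-3,5,7-tris(benzyloxy)-2-[3,4-bis(benzyloxy)phenyl]chroman-4-ol, all-cis | c9ccccc9COc1cc(OCc9ccccc9)c2c(c1)O[C@@H](c1ccc(OCc9ccccc9)c(OCc9ccccc9)c1)[C@@H](OCc9ccccc9)[C@H]2O | intermediate
29 | pentadeca-O-benzyl ether of 30: the 4β-yl ether of 20 (at C4 of its lower unit, trans to 3-OBn) with the C4 oxygen of 28 | c9ccccc9COc1cc(OCc9ccccc9)c2c(c1)O[C@H](c1ccc(OCc9ccccc9)c(OCc9ccccc9)c1)[C@H](OCc9ccccc9)[C@H]2c1c(OCc9ccccc9)cc(OCc9ccccc9)c2c1O[C@H](c1ccc(OCc9ccccc9)c(OCc9ccccc9)c1)[C@H](OCc9ccccc9)[C@H]2O[C@H]1c2c(OCc9ccccc9)cc(OCc9ccccc9)cc2O[C@@H](c2ccc(OCc9ccccc9)c(OCc9ccccc9)c2)[C@H]1OCc9ccccc9 | intermediate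
30 | CNP0310719.1: epicatechin-(4β→8)-epicatechin whose middle C4 (β, trans to 3-OH) is ether-linked to C4 of an all-cis (2S,3S,4S)-3',4',5,7-tetrahydroxyflavan-3,4-diol | Oc1cc(O)c2c(c1)O[C@H](c1ccc(O)c(O)c1)[C@H](O)[C@H]2c1c(O)cc(O)c2c1O[C@H](c1ccc(O)c(O)c1)[C@H](O)[C@H]2O[C@H]1c2c(O)cc(O)cc2O[C@@H](c2ccc(O)c(O)c2)[C@H]1O | target

## Step count and least certain steps

Total: 19 steps. Longest linear sequence: 12 steps (1 → 2 → 3 → 4 → 9 → 10 → 15 → 16 → 20 → 21 → 22 → 29 → 30, i.e. steps 1, 2, 3, 6, 7, 8, 9, 10, 11, 12, 18, 19).

**Step 8 (key step).** The most likely failure is poor facial selectivity at the methide carbon. The methide is flanked by four ortho substituents, so the geometry of its exocyclic double bond, on which the sense of induction at C4 depends, is not secured; should it react through the other geometry, the enantiomeric catalyst combined with equilibration at C3 would be tried first. In addition, slow bond formation at this crowded carbon leaves time for retro-addition and for capture of the methide by electron-rich rings. Fallback: the upper unit is attached by the cationic route, which is the shorter way to 20 and needs no catalyst-controlled centre. Setting out from 3, benzylic oxidation with DDQ in the presence of 2-ethoxyethanol would give 4β-(2-ethoxyethoxy)-3,5,7,3',4'-penta-O-benzyl-(−)-epicatechin F1. Friedel–Crafts coupling of F1 with an excess of 3 under catalytic trimethylsilyl triflate in CH2Cl2 at −78 °C, where attack trans to the 3-benzyloxy group and at C8 is the established preference, comes back to the route at 20.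

**Step 10.** The most likely failure is entry of the aryl group on the wrong face of the oxocarbenium ion, for instance by direct displacement within an ion pair of one sulfone anomer, giving the 2,3-trans isomer; loss of H3 to the enol ether is the second hazard. Fallback: the roles of aryl and hydrogen are exchanged, so that a nucleophile preferring that face now puts hydrogen where the aryl group went. Setting out from 15, Dess–Martin oxidation would give the lactone (3R,4R)-3,5,7-tris(benzyloxy)-4-(penta-O-benzylepicatechin-8-yl)chroman-2-one F4. Bromine–lithium exchange on 17 gives 3,4-bis(benzyloxy)phenyllithium F5, which adds once to F4 at −78 °C to give the hemiketal 2-[3,4-bis(benzyloxy)phenyl]-3,5,7-tris(benzyloxy)-4-(penta-O-benzylepicatechin-8-yl)chroman-2-ol F6. Ionic reduction of F6 with Et3SiH and BF3·OEt2 comes back to the route at 20.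

**Step 18.** The most likely failure is competition between the hydroxyl of 28 and its own nucleophilic ring A carbons (C6, C8) for the C4 cation, made worse if traces of acid re-ionise the ether and drain it into carbon–carbon linked products. Fallback: the ring A positions of the nucleophile are capped with bromine. Setting out from 28, NBS (2 equiv) would give (2S,3S,4S)-6,8-dibromo-3,5,7-tris(benzyloxy)-2-[3,4-bis(benzyloxy)phenyl]chroman-4-ol F9. Coupling of F9 with 22 under the conditions of step 18 gives the 6,8-dibromo derivative of 29 (bromines on ring A of the lower unit) F10. Hydrogenolysis of F10 over Pd(OH)2/C with Et3N removes the bromine atoms together with the benzyl groups and comes back to the route at 30.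

**Step 11.** The most likely failure is loss of site selectivity in the hydride abstraction (upper C4 methine, C2 positions, benzyl methylenes) or over-oxidation of the dimer. Fallback: the sulfur leaving group is installed on a monomer and the dimer is assembled by orthogonal activation, so that no dimer is oxidised. Setting out from 3, F1 is made as above and exchanged with 2,6-dimethylbenzenethiol and BF3·OEt2 to give 4β-(2,6-dimethylphenylthio)-3,5,7,3',4'-penta-O-benzyl-(−)-epicatechin F7. A second portion of F1 is coupled with an excess of F7 under BF3·OEt2 at −78 °C, a hard Lewis acid that leaves the sulfide alone, to give deca-O-benzyl epicatechin-(4β→8)-4β-(2,6-dimethylphenylthio)epicatechin F8. Activation of F8 with dimethyl(methylthio)sulfonium triflate and 2,6-di-tert-butyl-4-methylpyridine in the presence of 28 comes back to the route at 29.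

**Step 6.** The most likely failure is O-to-O silyl migration in the lithium alkoxide followed by elimination to 12, which would consume a second aryllithium; proton transfer from a benzylic methylene to 8 before it reaches the doubly ortho-substituted aldehyde is the other risk. Fallback: the polarity of the union is reversed and the silyl group avoided. Setting out from 4, lithiation and quenching with DMF would give 8-formyl-3,5,7,3',4'-penta-O-benzyl-(−)-epicatechin F2. 3,5-Bis(benzyloxy)phenol is deprotonated with EtMgBr to bromomagnesium 3,5-bis(benzyloxy)phenoxide F3, which adds through its ortho carbon to F2 in toluene (ortho-selective hydroxyalkylation of a magnesium phenoxide) and comes back to the route at 10.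

## Further compounds

F1 | step 8 | 4β-(2-ethoxyethoxy)-3,5,7,3',4'-penta-O-benzyl-(−)-epicatechin | c9ccccc9COc1cc(OCc9ccccc9)c2c(c1)O[C@H](c1ccc(OCc9ccccc9)c(OCc9ccccc9)c1)[C@H](OCc9ccccc9)[C@H]2OCCOCC
F2 | step 6 | 8-formyl-3,5,7,3',4'-penta-O-benzyl-(−)-epicatechin | O=Cc1c(OCc9ccccc9)cc(OCc9ccccc9)c2c1O[C@H](c1ccc(OCc9ccccc9)c(OCc9ccccc9)c1)[C@H](OCc9ccccc9)C2
F3 | step 6 | bromomagnesium 3,5-bis(benzyloxy)phenoxide | Br[Mg]Oc1cc(OCc9ccccc9)cc(OCc9ccccc9)c1
F4 | step 10 | (3R,4R)-3,5,7-tris(benzyloxy)-4-(penta-O-benzylepicatechin-8-yl)chroman-2-one | c9ccccc9COc1cc(OCc9ccccc9)c2c(c1)OC(=O)[C@H](OCc9ccccc9)[C@H]2c1c(OCc9ccccc9)cc(OCc9ccccc9)c2c1O[C@H](c1ccc(OCc9ccccc9)c(OCc9ccccc9)c1)[C@H](OCc9ccccc9)C2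
F5 | step 10 | 3,4-bis(benzyloxy)phenyllithium | [Li]c1ccc(OCc9ccccc9)c(OCc9ccccc9)c1
F6 | step 10 | 2-[3,4-bis(benzyloxy)phenyl]-3,5,7-tris(benzyloxy)-4-(penta-O-benzylepicatechin-8-yl)chroman-2-ol, 3,4-trans, C2 epimers | c9ccccc9COc1cc(OCc9ccccc9)c2c(c1)OC(O)(c1ccc(OCc9ccccc9)c(OCc9ccccc9)c1)[C@H](OCc9ccccc9)[C@H]2c1c(OCc9ccccc9)cc(OCc9ccccc9)c2c1O[C@H](c1ccc(OCc9ccccc9)c(OCc9ccccc9)c1)[C@H](OCc9ccccc9)C2
F7 | step 11 | 4β-(2,6-dimethylphenylthio)-3,5,7,3',4'-penta-O-benzyl-(−)-epicatechin | c9ccccc9COc1cc(OCc9ccccc9)c2c(c1)O[C@H](c1ccc(OCc9ccccc9)c(OCc9ccccc9)c1)[C@H](OCc9ccccc9)[C@H]2Sc1c(C)cccc1C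
F8 | step 11 | deca-O-benzyl epicatechin-(4β→8)-4β-(2,6-dimethylphenylthio)epicatechin | c9ccccc9COc1cc(OCc9ccccc9)c2c(c1)O[C@H](c1ccc(OCc9ccccc9)c(OCc9ccccc9)c1)[C@H](OCc9ccccc9)[C@H]2c1c(OCc9ccccc9)cc(OCc9ccccc9)c2c1O[C@H](c1ccc(OCc9ccccc9)c(OCc9ccccc9)c1)[C@H](OCc9ccccc9)[C@H]2Sc1c(C)cccc1C
F9 | step 18 | (2S,3S,4S)-6,8-dibromo-3,5,7-tris(benzyloxy)-2-[3,4-bis(benzyloxy)phenyl]chroman-4-ol, all-cis | c9ccccc9COc1c(Br)c(OCc9ccccc9)c2c(c1Br)O[C@@H](c1ccc(OCc9ccccc9)c(OCc9ccccc9)c1)[C@@H](OCc9ccccc9)[C@H]2O
F10 | step 18 | 6,8-dibromo derivative of 29 (bromines on ring A of the lower unit) | c9ccccc9COc1cc(OCc9ccccc9)c2c(c1)O[C@H](c1ccc(OCc9ccccc9)c(OCc9ccccc9)c1)[C@H](OCc9ccccc9)[C@H]2c1c(OCc9ccccc9)cc(OCc9ccccc9)c2c1O[C@H](c1ccc(OCc9ccccc9)c(OCc9ccccc9)c1)[C@H](OCc9ccccc9)[C@H]2O[C@H]1c2c(OCc9ccccc9)c(Br)c(OCc9ccccc9)c(Br)c2O[C@@H](c2ccc(OCc9ccccc9)c(OCc9ccccc9)c2)[C@H]1OCc9ccccc9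
A1 | alternative 1 | hub phenol from the benzannulation: upper unit at C8, open C2–C3–C4 chain at C4a, free hydroxyl at C8a, silyl ether at C5 | c9ccccc9COc1cc(OCc9ccccc9)c2c(c1)O[C@H](c1ccc(OCc9ccccc9)c(OCc9ccccc9)c1)[C@H](OCc9ccccc9)[C@H]2c1c(OCc9ccccc9)cc(O[Si](C(C)C)(C(C)C)C(C)C)c(C[C@@H](OCc9ccccc9)[C@@H](O[Si](C)(C)C(C)(C)C)c3ccc(OCc9ccccc9)c(OCc9ccccc9)c3)c1O
A2 | alternative 1 | 3-benzyloxy-4-(penta-O-benzylepicatechin-4β-yl)cyclobut-2-en-1-one, epimers at the ring carbon | c9ccccc9COc1cc(OCc9ccccc9)c2c(c1)O[C@H](c1ccc(OCc9ccccc9)c(OCc9ccccc9)c1)[C@H](OCc9ccccc9)[C@H]2C1C(=O)C=C1OCc9ccccc9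
A3 | alternative 1 | triisopropylsilyl ynol ether carrying the benzyloxy and tert-butyldimethylsilyloxy substituted 1-arylbutyl chain | CC(C)[Si](C(C)C)(C(C)C)OC#CC[C@@H](OCc9ccccc9)[C@@H](O[Si](C)(C)C(C)(C)C)c1ccc(OCc9ccccc9)c(OCc9ccccc9)c1
A4 | alternative 2 | 4-(dimer-4β-yloxy)-2-[3,4-bis(benzyloxy)phenyl]-5,7-bis(benzyloxy)-2H-chromene | c9ccccc9COc1cc(OCc9ccccc9)c2c(c1)O[C@H](c1ccc(OCc9ccccc9)c(OCc9ccccc9)c1)[C@H](OCc9ccccc9)[C@H]2c1c(OCc9ccccc9)cc(OCc9ccccc9)c2c1O[C@H](c1ccc(OCc9ccccc9)c(OCc9ccccc9)c1)[C@H](OCc9ccccc9)[C@H]2OC1=C[C@H](c4ccc(OCc9ccccc9)c(OCc9ccccc9)c4)Oc3cc(OCc9ccccc9)cc(OCc9ccccc9)c13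
A5 | alternative 2 | dimer-4β-yl 2-{1-[3,4-bis(benzyloxy)phenyl]allyloxy}-4,6-bis(benzyloxy)benzoate | c9ccccc9COc1cc(OCc9ccccc9)c2c(c1)O[C@H](c1ccc(OCc9ccccc9)c(OCc9ccccc9)c1)[C@H](OCc9ccccc9)[C@H]2c1c(OCc9ccccc9)cc(OCc9ccccc9)c2c1O[C@H](c1ccc(OCc9ccccc9)c(OCc9ccccc9)c1)[C@H](OCc9ccccc9)[C@H]2OC(=O)c1c(OCc9ccccc9)cc(OCc9ccccc9)cc1O[C@H](C=C)c1ccc(OCc9ccccc9)c(OCc9ccccc9)c1
A6 | alternative 3 | nona-O-benzyl epicatechin-(4β→8)-(2,3-cis-flavan-3,4-diol), C4 epimers of the lower ring | c9ccccc9COc1cc(OCc9ccccc9)c2c(c1)O[C@H](c1ccc(OCc9ccccc9)c(OCc9ccccc9)c1)[C@H](OCc9ccccc9)[C@H]2c1c(OCc9ccccc9)cc(OCc9ccccc9)c2c1O[C@H](c1ccc(OCc9ccccc9)c(OCc9ccccc9)c1)[C@H](O)C2O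
A7 | alternative 3 | 2-(penta-O-benzylepicatechin-4β-yl)-3,5-bis(benzyloxy)phenol | c9ccccc9COc1cc(OCc9ccccc9)c2c(c1)O[C@H](c1ccc(OCc9ccccc9)c(OCc9ccccc9)c1)[C@H](OCc9ccccc9)[C@H]2c1c(OCc9ccccc9)cc(OCc9ccccc9)cc1O
A8 | alternative 3 | cis-3-[3,4-bis(benzyloxy)phenyl]oxirane-2-carbaldehyde, the enantiomer leading to the (2R,3R) middle unit | O=C[C@H]1O[C@H]1c1ccc(OCc9ccccc9)c(OCc9ccccc9)c1
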